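The route rests on disconnecting C4–C4a of the flavan pyran (ring C). The key step is an AuCl3/AgOTf-catalysed 6-endo Friedel–Crafts opening of a terminal epoxide by C4a of phloroglucinol ring A, which closes ring C as the last ring. It exploits that C4a is the only free carbon ortho to O1, because C8 already carries the chalcane diarylmethine carbon, so the closure has one possible site. The precursor is an aryl ether whose O1–C2 bond and C2/C3 stereocentres come from SN2 opening of an epoxy alcohol (Sharpless asymmetric epoxidation) by the phenol of the upper half. That half's two stereocentres are set by iminium and enamine organocatalysis.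

Key step: step 9

Assumption: all starting materials, reagents and catalysts are purchased. The lactols and the 2-arylchroman intermediate are used as mixtures at C2, a carbon that ends as the CH2 group of the chalcane chain.

Step 1
Reactants: 1 3,4-bis(benzyloxy)benzaldehyde; 2 (triphenylphosphoranylidene)acetaldehyde
Product: 3 (E)-3-[3,4-bis(benzyloxy)phenyl]prop-2-enal
Conditions: toluene, 80 °C
Reagents that add atoms: none
Why: Wittig olefination with a stabilised ylide should give the (E)-enal.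

Step 2
Reactants: 3 (E)-3-[3,4-bis(benzyloxy)phenyl]prop-2-enal
Product: 4 (E)-3-[3,4-bis(benzyloxy)phenyl]prop-2-en-1-ol
Conditions: NaBH4, CeCl3·7H2O, MeOH/THF, 0 °C
Reagents that add atoms: none
Why: Luche reduction should deliver hydride 1,2 to the enal carbonyl and leave the alkene and the benzyl ethers untouched.

Step 3
Reactants: 4 (E)-3-[3,4-bis(benzyloxy)phenyl]prop-2-en-1-ol
Product: 5 [(2S,3S)-3-[3,4-bis(benzyloxy)phenyl]oxiran-2-yl]methanol (trans epoxide)
Conditions: Ti(OiPr)4 (10 mol %), L-(+)-diisopropyl tartrate (12 mol %), t-BuOOH, 4 Å MS, CH2Cl2, −20 °C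
Reagents that add atoms: tert-butyl hydroperoxide, CC(C)(C)OO
Why: Sharpless asymmetric epoxidation with the L-(+)-tartrate ligand should deliver oxygen to the face of the (E)-allylic alcohol that gives the (2S,3S)-epoxy alcohol, setting by reagent control the two carbons that become C3 and C2 of ring C.

Step 4
Reactants: 3 (E)-3-[3,4-bis(benzyloxy)phenyl]prop-2-enal; 6 3,5-bis(benzyloxy)phenol
Product: 7 (4R)-5,7-bis(benzyloxy)-4-[3,4-bis(benzyloxy)phenyl]chroman-2-ol (lactol as C2 anomers)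
Conditions: (R)-α,α-diphenylprolinol trimethylsilyl ether (20 mol %), PhCO2H (20 mol %), toluene, 0 to 23 °C
Reagents that add atoms: none
Why: In this iminium-catalysed Friedel–Crafts alkylation with hemiacetalisation, the phenol carbon ortho to OH should add to the β-carbon of the (E)-iminium ion on the face opposite the diphenyl(silyloxy)methyl group of the (R)-catalyst to set (4R), and the phenol oxygen then closes the lactol, which marks this oxygen as the future O1.

Step 5
Reactants: 7 (4R)-5,7-bis(benzyloxy)-4-[3,4-bis(benzyloxy)phenyl]chroman-2-ol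
Product: 9 (3R,4R)-5,7-bis(benzyloxy)-4-[3,4-bis(benzyloxy)phenyl]chromane-2,3-diol (3,4-cis), via aminooxy lactol 8 (not isolated)
Conditions: L-proline (20 mol %), PhNO (2.2 equiv), CHCl3, 0 °C; then CuSO4·5H2O (30 mol %), MeOH, 0 °C
Reagents that add atoms: nitrosobenzene, O=Nc1ccccc1
Why: In this proline-catalysed α-aminoxylation of the open-chain aldehyde tautomer (enamine catalysis), the carboxylic acid of L-proline should direct the nitroso oxygen to the enamine face that gives (3R), cis to the C4 aryl group, by catalyst control, and the N–O bond of 8 is then cleaved by the excess nitrosobenzene under CuSO4 catalysis.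

Step 6
Reactants: 9 (3R,4R)-5,7-bis(benzyloxy)-4-[3,4-bis(benzyloxy)phenyl]chromane-2,3-diol; 10 1,3,5-tris(benzyloxy)benzene
Product: 12 2-[(1R,2S)-1-[3,4-bis(benzyloxy)phenyl]-2-hydroxy-3-[2,4,6-tris(benzyloxy)phenyl]propyl]-3,5-bis(benzyloxy)phenol, via 2-arylchroman-3-ol 11 (not isolated)
Conditions: BF3·OEt2, CH2Cl2, −40 °C; then Et3SiH, −40 to 0 °C
Reagents that add atoms: none
Why: Friedel–Crafts C-arylation of the lactol oxocarbenium ion by the trialkoxybenzene (as in aryl C-glycoside synthesis) should give 11, whose O1–C2 bond, benzylic to the tris(benzyloxy)phenyl ring, ionises and is reduced by the silane (ionic hydrogenation, as in the reductive pyran cleavage of flavan-3-ols), so that the lactol carbon becomes CH2 and the phenol O1–H is released without touching the two stereocentres.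

Step 7
Reactants: 12 2-[(1R,2S)-1-[3,4-bis(benzyloxy)phenyl]-2-hydroxy-3-[2,4,6-tris(benzyloxy)phenyl]propyl]-3,5-bis(benzyloxy)phenol; 5 [(2S,3S)-3-[3,4-bis(benzyloxy)phenyl]oxiran-2-yl]methanol
Product: 13 (2S,3R)-3-[3,4-bis(benzyloxy)phenyl]-3-{3,5-bis(benzyloxy)-2-[(1R,2S)-1-[3,4-bis(benzyloxy)phenyl]-2-hydroxy-3-[2,4,6-tris(benzyloxy)phenyl]propyl]phenoxy}propane-1,2-diol
Conditions: Cs2CO3, DMF, 60 °C
Reagents that add atoms: none
Why: SN2 opening of the trans-3-arylglycidol by the caesium phenoxide at the benzylic epoxide carbon should proceed with inversion to give the (R)-aryl ether carbon (future C2) anti to the retained (S)-carbinol (future C3), the aliphatic hydroxyls not being deprotonated by the carbonate.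

Step 8
Reactants: 13 (2S,3R)-3-[3,4-bis(benzyloxy)phenyl]-3-{3,5-bis(benzyloxy)-2-[(1R,2S)-1-[3,4-bis(benzyloxy)phenyl]-2-hydroxy-3-[2,4,6-tris(benzyloxy)phenyl]propyl]phenoxy}propane-1,2-diol
Product: 15 (1R,2S)-1-[3,4-bis(benzyloxy)phenyl]-1-[2,4-bis(benzyloxy)-6-{(R)-[3,4-bis(benzyloxy)phenyl][(2S)-oxiran-2-yl]methoxy}phenyl]-3-[2,4,6-tris(benzyloxy)phenyl]propan-2-ol, via primary tosylate 14 (not isolated)
Conditions: TsCl, Bu2SnO (2 mol %), Et3N, CH2Cl2, 0 °C; then K2CO3, MeOH, 23 °C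
Reagents that add atoms: none
Why: Tin-acetal-mediated sulfonylation should select the primary hydroxyl of the 1,2-diol, and base-induced Williamson closure (3-exo-tet) then gives the terminal epoxide with retention at the carbinol carbon, the remote hindered secondary alcohol staying free.

Step 9
Reactants: 15 (1R,2S)-1-[3,4-bis(benzyloxy)phenyl]-1-[2,4-bis(benzyloxy)-6-{(R)-[3,4-bis(benzyloxy)phenyl][(2S)-oxiran-2-yl]methoxy}phenyl]-3-[2,4,6-tris(benzyloxy)phenyl]propan-2-ol
Product: 16 (2R,3S)-5,7-bis(benzyloxy)-2-[3,4-bis(benzyloxy)phenyl]-8-[(1R,2S)-1-[3,4-bis(benzyloxy)phenyl]-2-hydroxy-3-[2,4,6-tris(benzyloxy)phenyl]propyl]chroman-3-ol (nona-O-benzyl ether of the target)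
Conditions: AuCl3 (5 mol %), AgOTf (15 mol %), ClCH2CH2Cl, 23 °C
Reagents that add atoms: none
Why: The cationic gold species formed from AuCl3 and AgOTf activates the terminal epoxide, C4a of ring A attacks the primary epoxide carbon from the backside, and proton loss from the arenium ion restores aromaticity and frees the C3 hydroxyl. The closest known reaction type is the AuCl3/AgOTf-catalysed intramolecular Friedel–Crafts cycloalkylation of aryl glycidyl ethers to chroman-3-ols. Ring C closes in the 6-endo-tet mode by formation of the C4–C4a bond. No stereocentre is created: C2 (R) and C3 (S) are carried over from 15 because neither the O1–C2 bond nor the C3–O bond is broken, and their trans relationship was fixed by the anti epoxide opening of step 7. The step needs site selectivity on ring A, secured because C8 is substituted and C6 is para to O1 and cannot reach the epoxide, and 6-endo over 5-exo selectivity, favoured by attack at the unhindered primary carbon. Ionisation of the benzylic O1–C2 ether is the competing process and should be held back by the mild catalytic conditions at ambient temperature.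

Step 10
Reactants: 16 (2R,3S)-5,7-bis(benzyloxy)-2-[3,4-bis(benzyloxy)phenyl]-8-[(1R,2S)-1-[3,4-bis(benzyloxy)phenyl]-2-hydroxy-3-[2,4,6-tris(benzyloxy)phenyl]propyl]chroman-3-ol
Product: 17 (2R,3S)-2-(3,4-dihydroxyphenyl)-8-[(1R,2S)-1-(3,4-dihydroxyphenyl)-2-hydroxy-3-(2,4,6-trihydroxyphenyl)propyl]chromane-3,5,7-triol (the target)
Conditions: H2 (1 atm), Pd(OH)2/C, THF/MeOH, 23 °C
Reagents that add atoms: none
Why: Catalytic hydrogenolysis under neutral conditions should cleave the nine benzyl aryl ethers while the cyclic benzylic O1–C2 ether and the diarylmethine C–C bonds survive, as is usual for benzylated flavan-3-ols.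

Compound list
1 | 3,4-bis(benzyloxy)benzaldehyde | O=Cc1ccc(OCc2ccccc2)c(OCc2ccccc2)c1 | starting material
2 | (triphenylphosphoranylidene)acetaldehyde | O=CC=P(c1ccccc1)(c1ccccc1)c1ccccc1 | starting material
3 | (E)-3-[3,4-bis(benzyloxy)phenyl]prop-2-enal | O=C/C=C/c1ccc(OCc2ccccc2)c(OCc2ccccc2)c1 | intermediate
4 | (E)-3-[3,4-bis(benzyloxy)phenyl]prop-2-en-1-ol | OC/C=C/c1ccc(OCc2ccccc2)c(OCc2ccccc2)c1 | intermediate
5 | [(2S,3S)-3-[3,4-bis(benzyloxy)phenyl]oxiran-2-yl]methanol (trans) | OC[C@@H]1O[C@H]1c1ccc(OCc2ccccc2)c(OCc2ccccc2)c1 | intermediate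
6 | 3,5-bis(benzyloxy)phenol | Oc1cc(OCc2ccccc2)cc(OCc2ccccc2)c1 | starting material
7 | (4R)-5,7-bis(benzyloxy)-4-[3,4-bis(benzyloxy)phenyl]chroman-2-ol (C2 anomers) | OC1C[C@H](c2ccc(OCc3ccccc3)c(OCc3ccccc3)c2)c2c(OCc3ccccc3)cc(OCc3ccccc3)cc2O1 | intermediate
8 | (3R,4R)-5,7-bis(benzyloxy)-4-[3,4-bis(benzyloxy)phenyl]-3-[(phenylamino)oxy]chroman-2-ol (3,4-cis; C2 anomers) | OC1[C@H](ONc2ccccc2)[C@H](c2ccc(OCc3ccccc3)c(OCc3ccccc3)c2)c2c(OCc3ccccc3)cc(OCc3ccccc3)cc2O1 | intermediate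
9 | (3R,4R)-5,7-bis(benzyloxy)-4-[3,4-bis(benzyloxy)phenyl]chromane-2,3-diol (3,4-cis; C2 anomers) | OC1[C@H](O)[C@H](c2ccc(OCc3ccccc3)c(OCc3ccccc3)c2)c2c(OCc3ccccc3)cc(OCc3ccccc3)cc2O1 | intermediate
10 | 1,3,5-tris(benzyloxy)benzene | c1c(OCc2ccccc2)cc(OCc2ccccc2)cc1OCc1ccccc1 | starting material
11 | (3R,4R)-5,7-bis(benzyloxy)-4-[3,4-bis(benzyloxy)phenyl]-2-[2,4,6-tris(benzyloxy)phenyl]chroman-3-ol (C2 epimers) | C1(c2c(OCc3ccccc3)cc(OCc3ccccc3)cc2OCc2ccccc2)[C@H](O)[C@H](c2ccc(OCc3ccccc3)c(OCc3ccccc3)c2)c2c(OCc3ccccc3)cc(OCc3ccccc3)cc2O1 | intermediate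
12 | 2-[(1R,2S)-1-[3,4-bis(benzyloxy)phenyl]-2-hydroxy-3-[2,4,6-tris(benzyloxy)phenyl]propyl]-3,5-bis(benzyloxy)phenol | c1ccccc1COc1cc(OCc2ccccc2)cc(OCc2ccccc2)c1C[C@H](O)[C@H](c1ccc(OCc2ccccc2)c(OCc2ccccc2)c1)c1c(O)cc(OCc2ccccc2)cc1OCc1ccccc1 | intermediate
13 | (2S,3R)-3-[3,4-bis(benzyloxy)phenyl]-3-{3,5-bis(benzyloxy)-2-[(1R,2S)-1-[3,4-bis(benzyloxy)phenyl]-2-hydroxy-3-[2,4,6-tris(benzyloxy)phenyl]propyl]phenoxy}propane-1,2-diol | c1ccccc1COc1cc(OCc2ccccc2)cc(OCc2ccccc2)c1C[C@H](O)[C@H](c1ccc(OCc2ccccc2)c(OCc2ccccc2)c1)c1c(O[C@H](c2ccc(OCc3ccccc3)c(OCc3ccccc3)c2)[C@@H](O)CO)cc(OCc2ccccc2)cc1OCc1ccccc1 | intermediate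
14 | primary 4-methylbenzenesulfonate of 13: (2S,3R)-2-hydroxy-3-aryl-3-aryloxypropyl tosylate | c1ccccc1COc1cc(OCc2ccccc2)cc(OCc2ccccc2)c1C[C@H](O)[C@H](c1ccc(OCc2ccccc2)c(OCc2ccccc2)c1)c1c(O[C@H](c2ccc(OCc3ccccc3)c(OCc3ccccc3)c2)[C@@H](O)COS(=O)(=O)c2ccc(C)cc2)cc(OCc2ccccc2)cc1OCc1ccccc1 | intermediate
15 | (1R,2S)-1-[3,4-bis(benzyloxy)phenyl]-1-[2,4-bis(benzyloxy)-6-{(R)-[3,4-bis(benzyloxy)phenyl][(2S)-oxiran-2-yl]methoxy}phenyl]-3-[2,4,6-tris(benzyloxy)phenyl]propan-2-ol | c1ccccc1COc1cc(OCc2ccccc2)cc(OCc2ccccc2)c1C[C@H](O)[C@H](c1ccc(OCc2ccccc2)c(OCc2ccccc2)c1)c1c(O[C@H](c2ccc(OCc3ccccc3)c(OCc3ccccc3)c2)[C@@H]2CO2)cc(OCc2ccccc2)cc1OCc1ccccc1 | intermediate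
16 | (2R,3S)-5,7-bis(benzyloxy)-2-[3,4-bis(benzyloxy)phenyl]-8-[(1R,2S)-1-[3,4-bis(benzyloxy)phenyl]-2-hydroxy-3-[2,4,6-tris(benzyloxy)phenyl]propyl]chroman-3-ol | c1ccccc1COc1cc(OCc2ccccc2)c(C[C@H](O)[C@H](c2ccc(OCc3ccccc3)c(OCc3ccccc3)c2)c2c(OCc3ccccc3)cc(OCc3ccccc3)c3c2O[C@H](c2ccc(OCc4ccccc4)c(OCc4ccccc4)c2)[C@@H](O)C3)c(OCc2ccccc2)c1 | intermediate
17 | (2R,3S)-2-(3,4-dihydroxyphenyl)-8-[(1R,2S)-1-(3,4-dihydroxyphenyl)-2-hydroxy-3-(2,4,6-trihydroxyphenyl)propyl]chromane-3,5,7-triol (the target natural product) | Oc1cc(O)c(C[C@H](O)[C@H](c2ccc(O)c(O)c2)c2c(O)cc(O)c3c2O[C@H](c2ccc(O)c(O)c2)[C@@H](O)C3)c(O)c1 | target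

Total step count: 10. Longest linear sequence: 8 steps (steps 1, 4, 5, 6, 7, 8, 9, 10).

Steps most likely to fail

Step 5. Enamine formation from the hindered lactol may be slow, the C4 stereocentre may oppose the catalyst and erode facial selectivity, and the α-hydroxy aldehyde tautomer may isomerise. The fallback sets out from 7 and comes back at 9, replacing enamine catalysis by substrate control on a lactone enolate followed by inversion. Lactol 7 would be oxidised (PhI(OAc)2, TEMPO cat., CH2Cl2) to the dihydrocoumarin F1. Its potassium enolate (KN(SiMe3)2, THF, −78 °C) would be hydroxylated with 2-(phenylsulfonyl)-3-phenyloxaziridine on the face anti to the C4 aryl group to give the trans hydroxy lactone F2. Mitsunobu inversion (PPh3, DIAD, PhCO2H, THF) would give the cis benzoate F3. Reduction with iBu2AlH (CH2Cl2, −78 °C) would take the lactone to the lactol and cleave the benzoate, giving 9.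

Step 6. The ring-opened benzylic cation may be attacked by a second arene or rearrange by hydride shift to a ketone before the silane arrives, the lactol may self-condense during the Friedel–Crafts stage, or the oxocarbenium ion may be reduced before arylation. The fallback sets out from 9 and 10 and comes back at 12, forming the C–C bond by organometallic addition instead of through a cation. Arene 10 would be brominated (NBS, CH2Cl2, 0 °C) to 2-bromo-1,3,5-tris(benzyloxy)benzene F4. Bromine–lithium exchange (n-BuLi, THF, −78 °C) and addition of the aryllithium in excess to 9, which opens to the phenoxide aldehyde, would give the benzylic carbinol F5 as a mixture at the new carbinol carbon. Ionic deoxygenation of this alkoxy-stabilised benzylic alcohol (Et3SiH, CF3CO2H, CH2Cl2, 0 °C) would give 12.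

Step 9. The arene may attack the internal epoxide carbon (5-exo), or the Lewis acid may ionise the benzylic O1–C2 ether with loss of configuration at C2 or cleavage of the ether. The fallback sets out from 13 and comes back at 16, closing ring C by carbonyl Friedel–Crafts hydroxyalkylation instead of epoxide opening. The primary alcohol of 13 would be oxidised selectively (TEMPO cat., PhI(OAc)2, CH2Cl2) to the α-hydroxy aldehyde F6. With BF3·OEt2 and Et3SiH (CH2Cl2, −40 °C), C4a would add to the aldehyde (6-exo-trig) to give the flavan-3,4-diol F7. Its benzylic C4 hydroxyl would be ionised and reduced by the silane in the same flask, giving 16.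

Further compounds
F1 | step 5 | (4R)-5,7-bis(benzyloxy)-4-[3,4-bis(benzyloxy)phenyl]chroman-2-one | O=C1C[C@H](c2ccc(OCc3ccccc3)c(OCc3ccccc3)c2)c2c(OCc3ccccc3)cc(OCc3ccccc3)cc2O1
F2 | step 5 | (3S,4R)-5,7-bis(benzyloxy)-4-[3,4-bis(benzyloxy)phenyl]-3-hydroxychroman-2-one (3,4-trans) | O=C1[C@@H](O)[C@H](c2ccc(OCc3ccccc3)c(OCc3ccccc3)c2)c2c(OCc3ccccc3)cc(OCc3ccccc3)cc2O1
F3 | step 5 | (3R,4R)-5,7-bis(benzyloxy)-4-[3,4-bis(benzyloxy)phenyl]-2-oxochroman-3-yl benzoate (3,4-cis) | O=C1[C@H](OC(=O)c2ccccc2)[C@H](c2ccc(OCc3ccccc3)c(OCc3ccccc3)c2)c2c(OCc3ccccc3)cc(OCc3ccccc3)cc2O1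
F4 | step 6 | 2-bromo-1,3,5-tris(benzyloxy)benzene | Brc1c(OCc2ccccc2)cc(OCc2ccccc2)cc1OCc1ccccc1
F5 | step 6 | 2-[(1R,2R)-1-[3,4-bis(benzyloxy)phenyl]-2,3-dihydroxy-3-[2,4,6-tris(benzyloxy)phenyl]propyl]-3,5-bis(benzyloxy)phenol (C3 epimers) | c1ccccc1COc1cc(OCc2ccccc2)cc(OCc2ccccc2)c1C(O)[C@H](O)[C@H](c1ccc(OCc2ccccc2)c(OCc2ccccc2)c1)c1c(O)cc(OCc2ccccc2)cc1OCc1ccccc1
F6 | step 9 | (2R,3R)-3-[3,4-bis(benzyloxy)phenyl]-3-{3,5-bis(benzyloxy)-2-[(1R,2S)-1-[3,4-bis(benzyloxy)phenyl]-2-hydroxy-3-[2,4,6-tris(benzyloxy)phenyl]propyl]phenoxy}-2-hydroxypropanal | c1ccccc1COc1cc(OCc2ccccc2)cc(OCc2ccccc2)c1C[C@H](O)[C@H](c1ccc(OCc2ccccc2)c(OCc2ccccc2)c1)c1c(O[C@H](c2ccc(OCc3ccccc3)c(OCc3ccccc3)c2)[C@@H](O)C=O)cc(OCc2ccccc2)cc1OCc1ccccc1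
F7 | step 9 | (2R,3S)-5,7-bis(benzyloxy)-2-[3,4-bis(benzyloxy)phenyl]-8-[(1R,2S)-1-[3,4-bis(benzyloxy)phenyl]-2-hydroxy-3-[2,4,6-tris(benzyloxy)phenyl]propyl]chromane-3,4-diol (C4 epimers) | c1ccccc1COc1cc(OCc2ccccc2)c(C[C@H](O)[C@H](c2ccc(OCc3ccccc3)c(OCc3ccccc3)c2)c2c(OCc3ccccc3)cc(OCc3ccccc3)c3c2O[C@H](c2ccc(OCc4ccccc4)c(OCc4ccccc4)c2)[C@@H](O)C3O)c(OCc2ccccc2)c1
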